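**Retrosynthetic overview**
- The strategy rests on the two identical acyl arms on the cyclopentane (ring C1 CH2O–, C2 CH3, C3 O–, C5 CH(CH2OH)2). In each arm C3 is β to the ester carbonyl C1 and bonded to the alkenyl carbon C4 of the ethylidene enal (C5=CH, C6 methyl), so both C3–C4 bonds are cut as conjugate additions of one alkenyl boronate to a core bis-enoate.
- The bis-enoate comes from a cyclopentane diol and (E)-5,5-dimethoxypent-2-enoic acid by a two-fold Mitsunobu esterification, which also inverts the secondary carbinol to the required configuration.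
- The diol comes from (1S,4R)-cis-4-acetoxycyclopent-2-en-1-ol: malonate allylic alkylation, reduction, ketal formation, oxidation to the enone, vinyl cuprate addition with methylation, bulky-hydride reduction, ozonolysis.
- Rings: the cyclopentane is bought; the only ring made is the 1,3-dioxane ketal (step 3), which is opened again in the last step.
- After the key step: desilylation, MnO2 oxidation to the two enals, hydrolysis of all acetals.

Key step: step 16

Assumption: the facial model established for BINAP–rhodium additions to (E)-enoates ((S)-BINAP delivering to the α-si face) is taken to hold for this alkenyl donor, which assigns (R)-BINAP to the 3S series; if the sense were the reverse, (S)-BINAP would be used with no other change.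

**Route**

Step 1
Reactants: 1 (1S,4R)-cis-4-acetoxycyclopent-2-en-1-ol
Product: 2 dimethyl 2-[(1R,4S)-4-hydroxycyclopent-2-en-1-yl]propanedioate
Conditions: dimethyl malonate, NaH, Pd(PPh3)4 (3 mol %, zerovalent palladium), THF, 0 °C → rt
Reagents that add atoms: dimethyl malonate, COC(=O)CC(=O)OC
Why: Tsuji–Trost allylic alkylation: palladium ionises the acetate with inversion and the soft malonate anion attacks the allyl terminus remote from the hydroxyl on the face opposite the metal, so the malonyl group replaces the acetate with net retention and the 1,4-cis product keeps the configuration of that carbon.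

Step 2
Reactants: 2 dimethyl 2-[(1R,4S)-4-hydroxycyclopent-2-en-1-yl]propanedioate
Product: 3 2-[(1R,4S)-4-hydroxycyclopent-2-en-1-yl]propane-1,3-diol
Conditions: LiAlH4, THF, 0 °C → reflux; Rochelle salt work-up
Reagents that add atoms: none
Why: Hydride reduction of both malonate esters by LiAlH4, which leaves the isolated ring alkene and both stereocentres untouched.

Step 3
Reactants: 3 2-[(1R,4S)-4-hydroxycyclopent-2-en-1-yl]propane-1,3-diol
Product: 4 (1S,4R)-4-(2,2-dimethyl-1,3-dioxan-5-yl)cyclopent-2-en-1-ol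
Conditions: Me2C(OMe)2, PPTS (cat.), CH2Cl2, rt; aq. NaHCO3 work-up
Reagents that add atoms: 2,2-dimethoxypropane, COC(C)(C)OC
Why: Acid-catalysed transketalisation in which the 1,3-diol closes the six-membered isopropylidene ketal, while any mixed ketal on the lone secondary hydroxyl falls apart on work-up.

Step 4
Reactants: 4 (1S,4R)-4-(2,2-dimethyl-1,3-dioxan-5-yl)cyclopent-2-en-1-ol
Product: 5 (4R)-4-(2,2-dimethyl-1,3-dioxan-5-yl)cyclopent-2-en-1-one
Conditions: MnO2 (activated, excess), CH2Cl2, rt
Reagents that add atoms: none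
Why: Allylic alcohol oxidation with MnO2, a neutral heterogeneous oxidant that should not touch the ketal or racemise the γ-stereocentre.

Step 5
Reactants: 5 (4R)-4-(2,2-dimethyl-1,3-dioxan-5-yl)cyclopent-2-en-1-one
Product: 7 (2R,3S,4R)-4-(2,2-dimethyl-1,3-dioxan-5-yl)-3-ethenyl-2-methylcyclopentan-1-one, via bromomagnesium enolate 6 (not isolated)
Conditions: CH2=CHMgBr (2.2 equiv), CuBr·SMe2 (1.1 equiv), THF/Me2S, −78 °C; then HMPA, MeI (5 equiv), −78 → −20 °C; aq. NH4Cl
Reagents that add atoms: vinylmagnesium bromide, C=C[Mg]Br; iodomethane, CI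
Why: Tandem cuprate conjugate addition–enolate alkylation: the vinyl group should enter the β-carbon trans to the bulky dioxanyl group on the neighbouring carbon, and the regiodefined enolate should be methylated trans to the new vinyl group, giving the 2,3-trans-3,4-trans ketone.

Step 6
Reactants: 7 (2R,3S,4R)-4-(2,2-dimethyl-1,3-dioxan-5-yl)-3-ethenyl-2-methylcyclopentan-1-one
Product: 8 (1S,2R,3S,4R)-4-(2,2-dimethyl-1,3-dioxan-5-yl)-3-ethenyl-2-methylcyclopentan-1-ol
Conditions: LiBH(s-Bu)3, THF, −78 °C; then NaOH, H2O2, 0 °C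
Reagents that add atoms: none
Why: Bulky-hydride ketone reduction in which hydride should arrive on the face opposite the α-methyl group (also the face free of the dioxanyl group), setting the hydroxyl cis to methyl (1S), the epimer that step 11 inverts.

Step 7
Reactants: 8 (1S,2R,3S,4R)-4-(2,2-dimethyl-1,3-dioxan-5-yl)-3-ethenyl-2-methylcyclopentan-1-ol
Product: 10 (1S,2R,3S,4R)-4-(2,2-dimethyl-1,3-dioxan-5-yl)-3-(hydroxymethyl)-2-methylcyclopentan-1-ol, via aldehyde 9 (not isolated)
Conditions: O3, CH2Cl2/MeOH, −78 °C; then NaBH4, −78 °C → rt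
Reagents that add atoms: ozone, O=[O+][O-]
Why: Ozonolysis with reductive borohydride work-up turns the vinyl group into hydroxymethyl; the ketal has no acetal C–H for ozone to attack, and the aldehyde is reduced as it forms so its α-centre should not epimerise.

Step 8
Reactants: 11 methyl 3,3-dimethoxypropanoate
Product: 12 3,3-dimethoxypropanal
Conditions: i-Bu2AlH (1.05 equiv), CH2Cl2, −78 °C; Rochelle salt work-up; used crude at once
Reagents that add atoms: none
Why: Partial ester reduction by i-Bu2AlH at −78 °C, where the aluminium hemiacetal survives until work-up and then releases the aldehyde.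

Step 9
Reactants: 12 3,3-dimethoxypropanal
Product: 13 methyl (E)-5,5-dimethoxypent-2-enoate
Conditions: Ph3P=CHCO2Me, CH2Cl2, 0 °C → rt
Reagents that add atoms: methyl (triphenylphosphoranylidene)acetate, COC(=O)C=P(c1ccccc1)(c1ccccc1)c1ccccc1
Why: Wittig olefination with a stabilised ylide under neutral conditions should give the (E)-enoate and avoid base-induced loss of methanol from the β-acetal aldehyde.

Step 10
Reactants: 13 methyl (E)-5,5-dimethoxypent-2-enoate
Product: 14 (E)-5,5-dimethoxypent-2-enoic acid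
Conditions: LiOH, THF/H2O, 0 °C → rt; then cold dilute HCl to pH 4
Reagents that add atoms: lithium hydroxide, [Li+].[OH-]
Why: Ester saponification with LiOH at low temperature and careful acidification should leave the dimethyl acetal and the position of the alkene intact.

Step 11
Reactants: 10 (1S,2R,3S,4R)-4-(2,2-dimethyl-1,3-dioxan-5-yl)-3-(hydroxymethyl)-2-methylcyclopentan-1-ol; 14 (E)-5,5-dimethoxypent-2-enoic acid (3 equiv)
Product: 15 (1R,2R,3S,4R)-4-(2,2-dimethyl-1,3-dioxan-5-yl)-3-{[(E)-5,5-dimethoxypent-2-enoyloxy]methyl}-2-methylcyclopentyl (E)-5,5-dimethoxypent-2-enoate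
Conditions: PPh3 (3 equiv), DIAD (3 equiv), toluene/THF, 0 °C → rt
Reagents that add atoms: none
Why: Two-fold Mitsunobu esterification: the primary hydroxyl is acylated first and the secondary alkoxyphosphonium ion is then displaced by carboxylate in an SN2 step with inversion, turning the 1S carbinol into the required 1R ester (acyloxy trans to methyl).

Step 12
Reactants: 16 (E)-but-2-enal (crotonaldehyde)
Product: 18 (Z)-2-bromobut-2-enal, via 2,3-dibromobutanal 17 (not isolated)
Conditions: Br2, CH2Cl2, 0 °C; then Et3N, 0 °C → rt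
Reagents that add atoms: bromine, BrBr
Why: Bromine addition to the alkene followed by amine-induced loss of HBr through the enol(ate) (addition–elimination) should give the α-bromoenal with methyl trans to formyl, the more stable (Z) geometry.

Step 13
Reactants: 18 (Z)-2-bromobut-2-enal
Product: 19 (Z)-2-bromobut-2-en-1-ol
Conditions: NaBH4, CeCl3·7H2O, MeOH, 0 °C
Reagents that add atoms: none
Why: Luche 1,2-reduction of the enal should give the allylic alcohol without conjugate reduction, loss of bromide or change of alkene geometry.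

Step 14
Reactants: 19 (Z)-2-bromobut-2-en-1-ol
Product: 20 tert-butyl{[(2Z)-2-bromobut-2-en-1-yl]oxy}dimethylsilane
Conditions: TBSCl, imidazole, CH2Cl2, rt
Reagents that add atoms: tert-butyldimethylsilyl chloride, CC(C)(C)[Si](C)(C)Cl
Why: Standard silylation of a primary alcohol with a silyl chloride and imidazole.

Step 15
Reactants: 20 tert-butyl{[(2Z)-2-bromobut-2-en-1-yl]oxy}dimethylsilane
Product: 21 (E)-tert-butyldimethyl{[2-(4,4,5,5-tetramethyl-1,3,2-dioxaborolan-2-yl)but-2-en-1-yl]oxy}silane (boron cis to methyl)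
Conditions: B2pin2, PdCl2(PPh3)2 (3 mol %), PPh3 (6 mol %), KOPh, toluene, 50 °C
Reagents that add atoms: bis(pinacolato)diboron, CC1(C)OB(OC1(C)C)B1OC(C)(C)C(C)(C)O1
Why: Miyaura borylation of an alkenyl bromide, in which oxidative addition, phenoxide-assisted transmetallation and reductive elimination all proceed with retention, so boron should end cis to methyl.

Step 16
Reactants: 15 (1R,2R,3S,4R)-4-(2,2-dimethyl-1,3-dioxan-5-yl)-3-{[(E)-5,5-dimethoxypent-2-enoyloxy]methyl}-2-methylcyclopentyl (E)-5,5-dimethoxypent-2-enoate; 21 (E)-tert-butyldimethyl{[2-(4,4,5,5-tetramethyl-1,3,2-dioxaborolan-2-yl)but-2-en-1-yl]oxy}silane (5 equiv)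
Product: 22 (1R,2R,3S,4R)-4-(2,2-dimethyl-1,3-dioxan-5-yl)-2-methyl-3-{[(3S,4E)-4-(tert-butyldimethylsilyloxymethyl)-3-(2,2-dimethoxyethyl)hex-4-enoyloxy]methyl}cyclopentyl (3S,4E)-4-(tert-butyldimethylsilyloxymethyl)-3-(2,2-dimethoxyethyl)hex-4-enoate
Conditions: Rh(acac)(C2H4)2 (6 mol %), (R)-BINAP (7 mol %), K3PO4 (0.5 equiv), dioxane/H2O (10:1), 60–80 °C
Reagents that add atoms: none
Why: The alkenyl group passes from boron to a hydroxo-rhodium–BINAP species of monovalent rhodium with retention of alkene geometry, the enoate C=C inserts into the Rh–C bond, and water protonates the rhodium oxa-allyl enolate to release the β-alkenyl ester and regenerate Rh–OH. The closest known reaction type is the rhodium/BINAP-catalysed asymmetric 1,4-addition of aryl- and alkenylboron reagents to acyclic (E)-α,β-unsaturated esters (Hayashi–Miyaura reaction), used here with an α-branched alkenyl donor on both arms of one substrate. No ring is closed. Each new C3 stereocentre is set by the ligand alone: (R)-BINAP is expected to deliver the alkenyl group to the α-re (β-si) face of each (E)-enoate, which corresponds to 3S, and both enoates lie far enough from the ring stereocentres that the same sense should hold for the two arms. The step needs enantiofacial selectivity at each β-carbon (ligand), 1,4-addition only (soft alkenylrhodium with an ester acceptor) and retention of the alkene geometry (stereoretentive boron-to-rhodium transfer), while the bulky silyl ether should disfavour β-oxygen elimination from the alkenylrhodium and the mild phosphate base should spare the esters and the CH2 next to the acetal.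

Step 17
Reactants: 22 bis-silyl ether from step 16
Product: 23 (1R,2R,3S,4R)-4-(2,2-dimethyl-1,3-dioxan-5-yl)-2-methyl-3-{[(3S,4E)-3-(2,2-dimethoxyethyl)-4-(hydroxymethyl)hex-4-enoyloxy]methyl}cyclopentyl (3S,4E)-3-(2,2-dimethoxyethyl)-4-(hydroxymethyl)hex-4-enoate
Conditions: Bu4NF, AcOH (1:1), THF, 0 °C → rt
Reagents that add atoms: none
Why: Fluoride-mediated desilylation cleaves both Si–O bonds, and the acetic acid buffer keeps the freed allylic hydroxyl protonated so that it should not lactonise onto the ester five atoms away; the acetals are inert.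

Step 18
Reactants: 23 bis-allylic alcohol from step 17
Product: 24 (1R,2R,3S,4R)-4-(2,2-dimethyl-1,3-dioxan-5-yl)-2-methyl-3-{[(3S,4E)-3-(2,2-dimethoxyethyl)-4-formylhex-4-enoyloxy]methyl}cyclopentyl (3S,4E)-3-(2,2-dimethoxyethyl)-4-formylhex-4-enoate
Conditions: MnO2 (activated, excess), CH2Cl2, rt
Reagents that add atoms: none
Why: Allylic oxidation with MnO2 should take both primary allylic alcohols to the enals under neutral conditions, without over-oxidation and with the ethylidene geometry (methyl trans to formyl) unchanged.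

Step 19
Reactants: 24 bis-enal from step 18
Product: 25 (1R,2R,3S,4R)-4-(1,3-dihydroxypropan-2-yl)-3-{[(3S,4E)-4-formyl-3-(2-oxoethyl)hex-4-enoyloxy]methyl}-2-methylcyclopentyl (3S,4E)-4-formyl-3-(2-oxoethyl)hex-4-enoate (CNP0313563.1)
Conditions: 0.5 M aq. HCl, THF, 0 °C → rt
Reagents that add atoms: water, O
Why: Acid-catalysed hydrolysis in a water-rich medium should open the four dimethyl acetals and the isopropylidene ketal to the four aldehydes and the 1,3-diol; the esters survive and no stereocentre is α to a freed carbonyl.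

**Compound list**
1 | (1S,4R)-cis-4-acetoxycyclopent-2-en-1-ol | CC(=O)O[C@@H]1C[C@H](O)C=C1 | starting material
2 | dimethyl 2-[(1R,4S)-4-hydroxycyclopent-2-en-1-yl]propanedioate | COC(=O)C(C(=O)OC)[C@@H]1C[C@H](O)C=C1 | intermediate
3 | 2-[(1R,4S)-4-hydroxycyclopent-2-en-1-yl]propane-1,3-diol | OCC(CO)[C@@H]1C[C@H](O)C=C1 | intermediate
4 | (1S,4R)-4-(2,2-dimethyl-1,3-dioxan-5-yl)cyclopent-2-en-1-ol | CC1(C)OCC(CO1)[C@@H]2C[C@H](O)C=C2 | intermediate
5 | (4R)-4-(2,2-dimethyl-1,3-dioxan-5-yl)cyclopent-2-en-1-one | CC1(C)OCC(CO1)[C@@H]2CC(=O)C=C2 | intermediate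
6 | bromomagnesium (3S,4R)-4-(2,2-dimethyl-1,3-dioxan-5-yl)-3-ethenylcyclopent-1-en-1-olate | C=C[C@@H]1C=C(O[Mg]Br)C[C@H]1C2COC(C)(C)OC2 | intermediate (not isolated)
7 | (2R,3S,4R)-4-(2,2-dimethyl-1,3-dioxan-5-yl)-3-ethenyl-2-methylcyclopentan-1-one | C=C[C@@H]1[C@@H](C)C(=O)C[C@H]1C2COC(C)(C)OC2 | intermediate
8 | (1S,2R,3S,4R)-4-(2,2-dimethyl-1,3-dioxan-5-yl)-3-ethenyl-2-methylcyclopentan-1-ol | C=C[C@@H]1[C@@H](C)[C@@H](O)C[C@H]1C2COC(C)(C)OC2 | intermediate
9 | (1S,2R,3S,5S)-5-(2,2-dimethyl-1,3-dioxan-5-yl)-3-hydroxy-2-methylcyclopentane-1-carbaldehyde | O=C[C@@H]1[C@@H](C)[C@@H](O)C[C@H]1C2COC(C)(C)OC2 | intermediate (not isolated)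
10 | (1S,2R,3S,4R)-4-(2,2-dimethyl-1,3-dioxan-5-yl)-3-(hydroxymethyl)-2-methylcyclopentan-1-ol | OC[C@@H]1[C@@H](C)[C@@H](O)C[C@H]1C2COC(C)(C)OC2 | intermediate
11 | methyl 3,3-dimethoxypropanoate | COC(=O)CC(OC)OC | starting material
12 | 3,3-dimethoxypropanal | O=CCC(OC)OC | intermediate
13 | methyl (E)-5,5-dimethoxypent-2-enoate | COC(=O)/C=C/CC(OC)OC | intermediate
14 | (E)-5,5-dimethoxypent-2-enoic acid | OC(=O)/C=C/CC(OC)OC | intermediate
15 | (1R,2R,3S,4R)-4-(2,2-dimethyl-1,3-dioxan-5-yl)-3-{[(E)-5,5-dimethoxypent-2-enoyloxy]methyl}-2-methylcyclopentyl (E)-5,5-dimethoxypent-2-enoate | COC(OC)C/C=C/C(=O)OC[C@@H]1[C@@H](C)[C@H](OC(=O)/C=C/CC(OC)OC)C[C@H]1C2COC(C)(C)OC2 | intermediate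
16 | (E)-but-2-enal (crotonaldehyde) | C/C=C/C=O | starting material
17 | 2,3-dibromobutanal (racemic) | CC(Br)C(Br)C=O | intermediate (not isolated)
18 | (Z)-2-bromobut-2-enal | C/C=C(\Br)C=O | intermediate
19 | (Z)-2-bromobut-2-en-1-ol | C/C=C(\Br)CO | intermediate
20 | tert-butyl{[(2Z)-2-bromobut-2-en-1-yl]oxy}dimethylsilane | C/C=C(\Br)CO[Si](C)(C)C(C)(C)C | intermediate
21 | (E)-tert-butyldimethyl{[2-(4,4,5,5-tetramethyl-1,3,2-dioxaborolan-2-yl)but-2-en-1-yl]oxy}silane | C/C=C(/CO[Si](C)(C)C(C)(C)C)B1OC(C)(C)C(C)(C)O1 | intermediate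
22 | (1R,2R,3S,4R)-4-(2,2-dimethyl-1,3-dioxan-5-yl)-2-methyl-3-{[(3S,4E)-4-(tert-butyldimethylsilyloxymethyl)-3-(2,2-dimethoxyethyl)hex-4-enoyloxy]methyl}cyclopentyl (3S,4E)-4-(tert-butyldimethylsilyloxymethyl)-3-(2,2-dimethoxyethyl)hex-4-enoate | C/C=C(/CO[Si](C)(C)C(C)(C)C)[C@@H](CC(OC)OC)CC(=O)OC[C@@H]1[C@@H](C)[C@H](OC(=O)C[C@H](CC(OC)OC)/C(CO[Si](C)(C)C(C)(C)C)=C\C)C[C@H]1C2COC(C)(C)OC2 | intermediate
23 | (1R,2R,3S,4R)-4-(2,2-dimethyl-1,3-dioxan-5-yl)-2-methyl-3-{[(3S,4E)-3-(2,2-dimethoxyethyl)-4-(hydroxymethyl)hex-4-enoyloxy]methyl}cyclopentyl (3S,4E)-3-(2,2-dimethoxyethyl)-4-(hydroxymethyl)hex-4-enoate | C/C=C(/CO)[C@@H](CC(OC)OC)CC(=O)OC[C@@H]1[C@@H](C)[C@H](OC(=O)C[C@H](CC(OC)OC)/C(CO)=C\C)C[C@H]1C2COC(C)(C)OC2 | intermediate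
24 | (1R,2R,3S,4R)-4-(2,2-dimethyl-1,3-dioxan-5-yl)-2-methyl-3-{[(3S,4E)-3-(2,2-dimethoxyethyl)-4-formylhex-4-enoyloxy]methyl}cyclopentyl (3S,4E)-3-(2,2-dimethoxyethyl)-4-formylhex-4-enoate | C/C=C(/C=O)[C@@H](CC(OC)OC)CC(=O)OC[C@@H]1[C@@H](C)[C@H](OC(=O)C[C@H](CC(OC)OC)/C(C=O)=C\C)C[C@H]1C2COC(C)(C)OC2 | intermediate
25 | (1R,2R,3S,4R)-4-(1,3-dihydroxypropan-2-yl)-3-{[(3S,4E)-4-formyl-3-(2-oxoethyl)hex-4-enoyloxy]methyl}-2-methylcyclopentyl (3S,4E)-4-formyl-3-(2-oxoethyl)hex-4-enoate | C/C=C(/C=O)[C@@H](CC=O)CC(=O)OC[C@@H]1[C@@H](C)[C@H](OC(=O)C[C@H](CC=O)/C(C=O)=C\C)C[C@H]1C(CO)CO | target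

**Step count**
Total: 19 steps. Longest linear sequence: 12 steps (steps 1–7, 11, 16–19).

**Steps most likely to fail**

1. Step 16. The hindered α-branched alkenyl group may transfer slowly from boron to rhodium, so that protodeboronation, β-oxygen elimination from the alkenylrhodium, incomplete reaction of the second arm or weak facial control take over. Fallback, setting out from acid 14, bromide 20 and diol 10 and coming back at 22:
   - Acid 14 would be converted through its pivaloyl mixed anhydride with lithiated (4R)-4-phenyl-1,3-oxazolidin-2-one into (4R)-3-[(2E)-5,5-dimethoxypent-2-enoyl]-4-phenyl-1,3-oxazolidin-2-one F1.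
   - Bromide 20 would be lithiated (t-BuLi, Et2O, −78 °C), passed to magnesium (MgBr2·OEt2) and to copper (CuBr·SMe2), and added to F1 at −78 → −20 °C. The magnesium-chelated imide should be attacked on the face away from the phenyl group, giving (4R)-3-[(3S,4E)-4-(tert-butyldimethylsilyloxymethyl)-3-(2,2-dimethoxyethyl)hex-4-enoyl]-4-phenyl-1,3-oxazolidin-2-one F2.
   - LiOH/H2O2 would release (3S,4E)-4-(tert-butyldimethylsilyloxymethyl)-3-(2,2-dimethoxyethyl)hex-4-enoic acid F3.
   - Two-fold Mitsunobu esterification of diol 10 with F3 (conditions of step 11) would give 22.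

2. Step 11. Elimination at the activated secondary carbinol or incomplete inversion may compete with substitution. Fallback, setting out from diol 10 and coming back at 15: MsCl/Et3N would give (1S,2R,3S,4R)-4-(2,2-dimethyl-1,3-dioxan-5-yl)-2-methyl-3-[(methylsulfonyloxy)methyl]cyclopentyl methanesulfonate F4. Both sulfonates would then be displaced by the caesium salt of acid 14 (Cs2CO3, DMF, 50–60 °C), the secondary one with inversion, to give 15.

3. Step 5. Proton transfer between the product ketone and the enolate may lead to methylation at C5 or to double methylation, or the magnesium enolate may alkylate sluggishly. Fallback, setting out from enone 5 and coming back at 7: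
   - I2/pyridine in CH2Cl2 would give (4S)-4-(2,2-dimethyl-1,3-dioxan-5-yl)-2-iodocyclopent-2-en-1-one F5.
   - Stille coupling with Me4Sn (Pd2(dba)3, AsPh3, CuI, NMP) would give (4R)-4-(2,2-dimethyl-1,3-dioxan-5-yl)-2-methylcyclopent-2-en-1-one F6.
   - Vinyl cuprate addition (CH2=CHMgBr, CuBr·SMe2, TMSCl, THF, −78 °C) trans to the dioxanyl group, hydrolysis of the silyl enol ether and equilibration of C2 with DBU to the all-trans isomer would give 7.

**Further compounds**
F1 | step 16 | (4R)-3-[(2E)-5,5-dimethoxypent-2-enoyl]-4-phenyl-1,3-oxazolidin-2-one | O=C1OC[C@@H](c2ccccc2)N1C(=O)/C=C/CC(OC)OC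
F2 | step 16 | (4R)-3-[(3S,4E)-4-(tert-butyldimethylsilyloxymethyl)-3-(2,2-dimethoxyethyl)hex-4-enoyl]-4-phenyl-1,3-oxazolidin-2-one | O=C1OC[C@@H](c2ccccc2)N1C(=O)C[C@H](CC(OC)OC)/C(CO[Si](C)(C)C(C)(C)C)=C\C
F3 | step 16 | (3S,4E)-4-(tert-butyldimethylsilyloxymethyl)-3-(2,2-dimethoxyethyl)hex-4-enoic acid | OC(=O)C[C@H](CC(OC)OC)/C(CO[Si](C)(C)C(C)(C)C)=C\C
F4 | step 11 | (1S,2R,3S,4R)-4-(2,2-dimethyl-1,3-dioxan-5-yl)-2-methyl-3-[(methylsulfonyloxy)methyl]cyclopentyl methanesulfonate | CS(=O)(=O)OC[C@@H]1[C@@H](C)[C@@H](OS(C)(=O)=O)C[C@H]1C2COC(C)(C)OC2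
F5 | step 5 | (4S)-4-(2,2-dimethyl-1,3-dioxan-5-yl)-2-iodocyclopent-2-en-1-one | CC1(C)OCC(CO1)[C@@H]2CC(=O)C(I)=C2
F6 | step 5 | (4R)-4-(2,2-dimethyl-1,3-dioxan-5-yl)-2-methylcyclopent-2-en-1-one | CC1(C)OCC(CO1)[C@@H]2CC(=O)C(C)=C2
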